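**Plan**
- Retrosynthesis: the two O–CH2OMe acetals on O5 and O7, the O3–CH3 bond and the C3–O bond are cut first, leaving a 3-unsubstituted flavone. Ring C of that flavone is then cut at C4a–C4, C4–C3 and O1–C2 together.
- Enabling feature: C4 is a single carbonyl carbon bridging C4a of ring A and the C3=C2 pair that holds ring B, and O1 sits on C8a next to C4a. C4 can therefore be carbon monoxide, C3/C2 a terminal arylacetylene, and C4a/C8a–O1 an ortho-iodophenol.
- Forward order: rings A and B are bought as benzene rings. Ring A gains its fourth oxygen (the later O5) by C–H borylation/oxidation and its iodine on a symmetric diol with only one kind of C–H. Ring B gains the prenyl ether and the alkyne. Ring C is the only ring built, in the three-component step.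
- End game: C3 is metalated, borylated and oxidised, O3 is methylated, and both MOM groups are removed under buffered, non-protic conditions that spare the prenyl ether.
- Stereochemistry: none has to be created, because the target has no stereocentre and its prenyl double bond ends in two methyl groups.

Key step: step 9

Remark: the target is achiral, so its constitution alone defines a single compound and no step has to control configuration.

**Step 1**
Reactants: 1 2-methoxyresorcinol (2-methoxybenzene-1,3-diol)
Product: 2 2-methoxy-1,3-bis(triisopropylsilyloxy)benzene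
Conditions: TIPSCl (2.4 equiv), imidazole (5 equiv), DMF, rt to 40 °C
Reagents that add atoms: triisopropylsilyl chloride, CC(C)[Si](Cl)(C(C)C)C(C)C
Why: Imidazole-promoted silylation of phenols gives bulky, base-stable TIPS ethers that shield both neighbouring C–H bonds and, unlike arylmethyl ethers, bring in no aromatic C–H bond that could compete in the following borylation.

**Step 2**
Reactants: 2 2-methoxy-1,3-bis(triisopropylsilyloxy)benzene
Product: 4 4-methoxy-3,5-bis(triisopropylsilyloxy)phenol, via pinacol arylboronate 3 (not isolated)
Conditions: [Ir(OMe)(cod)]2 (1.5 mol %), dtbpy (3 mol %), B2pin2 (1.0 equiv), THF, 80 °C; then 30% H2O2, aq NaOH, THF, 0 °C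
Reagents that add atoms: bis(pinacolato)diboron, CC1(C)OB(OC1(C)C)B1OC(C)(C)C(C)(C)O1 (boron and pinacol held only in 3); hydrogen peroxide, OO (the new phenol oxygen)
Why: Iridium-catalysed aromatic C–H borylation is sterically governed and only C5–H of a 1,2,3-trisubstituted benzene lacks an ortho substituent, so a single boronate should form, which alkaline peroxide turns into the phenol in the same flask (one-pot C–H borylation/oxidation).

**Step 3**
Reactants: 4 4-methoxy-3,5-bis(triisopropylsilyloxy)phenol
Product: 5 2-methoxy-5-(methoxymethoxy)-1,3-bis(triisopropylsilyloxy)benzene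
Conditions: MOMCl (1.5 equiv), i-Pr2NEt (2 equiv), CH2Cl2, 0 °C to rt
Reagents that add atoms: chloromethyl methyl ether, COCCl
Why: O-Alkylation of the only free, unhindered phenol with an α-chloro ether (MOM protection) is routine and leaves the silyl ethers untouched.

**Step 4**
Reactants: 5 2-methoxy-5-(methoxymethoxy)-1,3-bis(triisopropylsilyloxy)benzene
Product: 6 2-methoxy-5-(methoxymethoxy)benzene-1,3-diol
Conditions: TBAF (2.2 equiv), AcOH (2.2 equiv), THF, 0 °C
Reagents that add atoms: none
Why: Fluoride-induced desilylation of aryl silyl ethers is fast, the acetic acid buffer keeps the electron-rich phenols protonated and safe from air oxidation, and the MOM acetal is inert to fluoride.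

**Step 5**
Reactants: 6 2-methoxy-5-(methoxymethoxy)benzene-1,3-diol
Product: 7 4-iodo-2-methoxy-5-(methoxymethoxy)benzene-1,3-diol
Conditions: NIS (1.0 equiv, added in portions), MeCN, −20 °C, dark
Reagents that add atoms: N-iodosuccinimide, O=C1CCC(=O)N1I
Why: Electrophilic aromatic iodination of a mirror-symmetric diol whose two C–H positions are equivalent (each ortho to one OH, para to the other, ortho to OMOM) can give only one mono-iodide, and the acid-free reagent keeps the acetal intact.

**Step 6**
Reactants: 7 4-iodo-2-methoxy-5-(methoxymethoxy)benzene-1,3-diol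
Product: 8 2-iodo-6-methoxy-3,5-bis(methoxymethoxy)phenol
Conditions: MOMCl (1.0 equiv, slow addition), i-Pr2NEt (1.2 equiv), CH2Cl2, −20 to 0 °C
Reagents that add atoms: chloromethyl methyl ether, COCCl
Why: Site-selective mono-etherification as known for 4-haloresorcinols, which react at the oxygen para to halogen, should operate here because the hydroxyl between iodine and methoxy is shielded on both sides while the other one has a C–H neighbour.

**Step 7**
Reactants: 9 4-hydroxybenzaldehyde; 10 prenyl bromide (1-bromo-3-methylbut-2-ene)
Product: 11 4-(3-methylbut-2-enyloxy)benzaldehyde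
Conditions: K2CO3 (1.5 equiv), acetone, reflux
Reagents that add atoms: none
Why: Williamson ether synthesis of an acidic phenol with a primary allylic bromide proceeds by SN2 at oxygen under weak base.

**Step 8**
Reactants: 11 4-(3-methylbut-2-enyloxy)benzaldehyde
Product: 12 1-ethynyl-4-(3-methylbut-2-enyloxy)benzene
Conditions: dimethyl (1-diazo-2-oxopropyl)phosphonate (1.3 equiv), K2CO3 (2 equiv), MeOH, rt
Reagents that add atoms: dimethyl (1-diazo-2-oxopropyl)phosphonate, CC(=O)C(=[N+]=[N-])P(=O)(OC)OC
Why: The Ohira–Bestmann variant of the Seyferth–Gilbert homologation converts aromatic aldehydes into terminal alkynes under mild carbonate conditions that do not touch the prenyl ether.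

**Step 9**
Reactants: 8 2-iodo-6-methoxy-3,5-bis(methoxymethoxy)phenol; 12 1-ethynyl-4-(3-methylbut-2-enyloxy)benzene; 13 carbon monoxide
Product: 16 8-methoxy-5,7-bis(methoxymethoxy)-4'-(3-methylbut-2-enyloxy)flavone, via aryl ynone 14 (not isolated), via diethylamino enaminone 15 (not isolated)
Conditions: PdCl2(dppf) (5 mol %), CO (5 bar), 12 (1.3 equiv), Et2NH (4 equiv), DMF, 60 °C, no copper salt
Reagents that add atoms: diethylamine, CCNCC (nitrogen and ethyl groups held only in 15)
Why: Pd(0) inserts into the C–I bond of 8, migratory insertion of CO gives the aroyl-palladium species, and the acetylide formed from 12 and the amine is transferred and reductively eliminated to ynone 14, which sets C4a–C4 and C4–C3. Diethylamine then adds in conjugate fashion to give enaminone 15, the neighbouring phenol attacks its β-carbon, and loss of the amine forms O1–C2. The reaction type is the known carbonylative Sonogashira coupling/cyclisation of 2-iodophenols with terminal arylacetylenes to flavones. Ring C closes in a 6-endo sense (6-endo-trig addition–elimination on 15, overall equal to 6-endo-dig on 14), and no stereocentre is formed. Flavone rather than aurone (5-exo) is required and the secondary amine secures this because only the β-carbon of 15 is electrophilic, while CO uptake before alkynylation is favoured by the electron-rich aryl–palladium bond, the CO pressure and the absence of copper. Closure through the oxygen beside the methoxy-bearing carbon is secured because it is the only free hydroxyl ortho to the new acyl group, the other ortho oxygen being locked as its MOM ether.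

**Step 10**
Reactants: 16 8-methoxy-5,7-bis(methoxymethoxy)-4'-(3-methylbut-2-enyloxy)flavone
Product: 19 3-hydroxy-8-methoxy-5,7-bis(methoxymethoxy)-4'-(3-methylbut-2-enyloxy)flavone, via 3-lithioflavone 17 (not isolated), via dimethyl flavon-3-ylboronate 18 (not isolated)
Conditions: LDA (1.4 equiv), THF, −78 °C; B(OMe)3 (3 equiv), −78 to 0 °C; then 30% H2O2, aq NaOH, 0 °C
Reagents that add atoms: lithium diisopropylamide, [Li+].CC(C)[N-]C(C)C (lithium held only in 17); trimethyl borate, COB(OC)OC (boron and methoxy groups held only in 18); hydrogen peroxide, OO (the 3-oxygen)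
Why: Flavones are deprotonated by LDA at C3 (known vinylic lithiation next to the carbonyl), and borate trapping followed by alkaline peroxide oxidation delivers the flavonol with a nucleophilic oxidant that does not epoxidise the electron-rich prenyl alkene.

**Step 11**
Reactants: 19 3-hydroxy-8-methoxy-5,7-bis(methoxymethoxy)-4'-(3-methylbut-2-enyloxy)flavone
Product: 20 3,8-dimethoxy-5,7-bis(methoxymethoxy)-4'-(3-methylbut-2-enyloxy)flavone
Conditions: MeI (2 equiv), K2CO3 (2 equiv), acetone, 40 °C
Reagents that add atoms: iodomethane, CI
Why: Williamson O-methylation of the acidic enolic 3-hydroxyl, the only free OH in the molecule, is standard flavonol chemistry.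

**Step 12**
Reactants: 20 3,8-dimethoxy-5,7-bis(methoxymethoxy)-4'-(3-methylbut-2-enyloxy)flavone
Product: 22 5,7-dihydroxy-3,8-dimethoxy-4'-(3-methylbut-2-enyloxy)flavone (target), via bis(trimethylsilyl) ether 21 (not isolated)
Conditions: TMSOTf (6 equiv), 2,2'-bipyridyl (9 equiv), MeCN, 0 °C to rt; then H2O, rt
Reagents that add atoms: trimethylsilyl trifluoromethanesulfonate, C[Si](C)(C)OS(=O)(=O)C(F)(F)F (silicon held only in 21)
Why: The silyl triflate/2,2'-bipyridyl cleavage of aromatic MOM ethers runs through aryl silyl ethers without free Brønsted acid, so both acetals should fall to phenols on addition of water while the acid-labile prenyl aryl ether, its alkene and the two methyl ethers remain.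

**Compound list**
1 | 2-methoxyresorcinol | COc1c(O)cccc1O | starting material
2 | 2-methoxy-1,3-bis(triisopropylsilyloxy)benzene | COc1c(O[Si](C(C)C)(C(C)C)C(C)C)cccc1O[Si](C(C)C)(C(C)C)C(C)C | intermediate
3 | 2-[4-methoxy-3,5-bis(triisopropylsilyloxy)phenyl]-4,4,5,5-tetramethyl-1,3,2-dioxaborolane | COc1c(O[Si](C(C)C)(C(C)C)C(C)C)cc(B2OC(C)(C)C(C)(C)O2)cc1O[Si](C(C)C)(C(C)C)C(C)C | intermediate
4 | 4-methoxy-3,5-bis(triisopropylsilyloxy)phenol | COc1c(O[Si](C(C)C)(C(C)C)C(C)C)cc(O)cc1O[Si](C(C)C)(C(C)C)C(C)C | intermediate
5 | 2-methoxy-5-(methoxymethoxy)-1,3-bis(triisopropylsilyloxy)benzene | COCOc1cc(O[Si](C(C)C)(C(C)C)C(C)C)c(OC)c(O[Si](C(C)C)(C(C)C)C(C)C)c1 | intermediate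
6 | 2-methoxy-5-(methoxymethoxy)benzene-1,3-diol | COCOc1cc(O)c(OC)c(O)c1 | intermediate
7 | 4-iodo-2-methoxy-5-(methoxymethoxy)benzene-1,3-diol | COCOc1cc(O)c(OC)c(O)c1I | intermediate
8 | 2-iodo-6-methoxy-3,5-bis(methoxymethoxy)phenol | COc1c(OCOC)cc(OCOC)c(I)c1O | intermediate
9 | 4-hydroxybenzaldehyde | O=Cc1ccc(O)cc1 | starting material
10 | prenyl bromide (1-bromo-3-methylbut-2-ene) | CC(C)=CCBr | starting material
11 | 4-(3-methylbut-2-enyloxy)benzaldehyde | CC(C)=CCOc1ccc(C=O)cc1 | intermediate
12 | 1-ethynyl-4-(3-methylbut-2-enyloxy)benzene | C#Cc1ccc(OCC=C(C)C)cc1 | intermediate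
13 | carbon monoxide | [C-]#[O+] | starting material
14 | 1-[2-hydroxy-3-methoxy-4,6-bis(methoxymethoxy)phenyl]-3-[4-(3-methylbut-2-enyloxy)phenyl]prop-2-yn-1-one | COc1c(OCOC)cc(OCOC)c(C(=O)C#Cc2ccc(OCC=C(C)C)cc2)c1O | intermediate
15 | (E)-3-(diethylamino)-1-[2-hydroxy-3-methoxy-4,6-bis(methoxymethoxy)phenyl]-3-[4-(3-methylbut-2-enyloxy)phenyl]prop-2-en-1-one | COc1c(OCOC)cc(OCOC)c(C(=O)/C=C(\c2ccc(OCC=C(C)C)cc2)N(CC)CC)c1O | intermediate
16 | 8-methoxy-5,7-bis(methoxymethoxy)-4'-(3-methylbut-2-enyloxy)flavone | COc1c(OCOC)cc(OCOC)c2c1oc(-c1ccc(OCC=C(C)C)cc1)cc2=O | intermediate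
17 | 3-lithio-8-methoxy-5,7-bis(methoxymethoxy)-4'-(3-methylbut-2-enyloxy)flavone | COc1c(OCOC)cc(OCOC)c2c1oc(-c1ccc(OCC=C(C)C)cc1)c([Li])c2=O | intermediate
18 | dimethyl [8-methoxy-5,7-bis(methoxymethoxy)-4'-(3-methylbut-2-enyloxy)flavon-3-yl]boronate | COc1c(OCOC)cc(OCOC)c2c1oc(-c1ccc(OCC=C(C)C)cc1)c(B(OC)OC)c2=O | intermediate
19 | 3-hydroxy-8-methoxy-5,7-bis(methoxymethoxy)-4'-(3-methylbut-2-enyloxy)flavone | COc1c(OCOC)cc(OCOC)c2c1oc(-c1ccc(OCC=C(C)C)cc1)c(O)c2=O | intermediate
20 | 3,8-dimethoxy-5,7-bis(methoxymethoxy)-4'-(3-methylbut-2-enyloxy)flavone | COc1c(OCOC)cc(OCOC)c2c1oc(-c1ccc(OCC=C(C)C)cc1)c(OC)c2=O | intermediate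
21 | 3,8-dimethoxy-4'-(3-methylbut-2-enyloxy)-5,7-bis(trimethylsilyloxy)flavone | COc1c(O[Si](C)(C)C)cc(O[Si](C)(C)C)c2c1oc(-c1ccc(OCC=C(C)C)cc1)c(OC)c2=O | intermediate
22 | 5,7-dihydroxy-3,8-dimethoxy-4'-prenyloxyflavone | COc1c(-c2ccc(OCC=C(C)C)cc2)oc2c(OC)c(O)cc(O)c2c1=O | target

**Totals**
Total step count: 12. Longest linear sequence: 10 (steps 1–6 and 9–12). The alkyne arm (steps 7 and 8) is convergent.

**Steps most likely to fail**

1. Step 9.
 - What may go wrong: oxidative addition into a C–I bond flanked by two oxygen substituents on a very electron-rich ring may be slow. Alkynylation may precede CO uptake and be followed by closure to a benzofuran. Diethylamine may intercept the aroyl-palladium species by aminocarbonylation. Palladium may ionise the prenyl ether.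
 - Fallback: it sets out from 8 and 12 and comes back at 14, and through it at 16, without palladium or CO. Alkyne 12 is deprotonated with n-BuLi (THF, −78 °C) and acylated with N-methoxy-N-methylcarbamoyl chloride to the Weinreb amide N-methoxy-N-methyl-3-[4-(3-methylbut-2-enyloxy)phenyl]prop-2-ynamide F1.
 - Iodophenol 8 is treated with n-BuLi (2.1 equiv, THF, −78 °C), which first removes the phenol proton and then exchanges iodine for lithium. Addition of F1 should give ynone 14 as an isolated compound.
 - Warming 14 with Et2NH in DMF closes ring C by way of 15 to 16. The same three bonds are formed, one after the other, and C4 then comes from the carbamoyl chloride.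

2. Step 6.
 - What may go wrong: discrimination between the two hydroxyls may be poor, and double acetalisation may occur, because the small and reactive chloro ether feels steric differences only weakly.
 - Fallback: it sets out from 7 and comes back at 16, and it leaves the choice between the two oxygens to the ring closure itself. Diol 7 is peracetylated (Ac2O, pyridine) to 4-iodo-2-methoxy-5-(methoxymethoxy)-1,3-phenylene diacetate F2.
 - F2 is coupled with 12 and 13 under amine-rich carbonylative conditions, a reaction type known for 2-iodophenyl acetates. The less electron-rich ring should also speed up oxidative addition.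
 - Diethylamine cleaves both acetates in the flask, and only the oxygen ortho to the new acyl group can cyclise. This should give 7-hydroxy-8-methoxy-5-(methoxymethoxy)-4'-(3-methylbut-2-enyloxy)flavone F3.
 - MOMCl/i-Pr2NEt on the single remaining hydroxyl of F3 leads to 16.

3. Step 12.
 - What may go wrong: the prenyl–oxygen bond may ionise, or the prenyl alkene may be attacked by the silyl Lewis acid. Acetal cleavage at O7 may also stall because the reagent is tied up by the pyranone carbonyl.
 - Fallback: it sets out from 20 and comes back at 22 by accepting loss of the prenyl group and putting it back last. Heating 20 with HCl in MeOH strips both MOM groups and the prenyl ether to give 5,7,4'-trihydroxy-3,8-dimethoxyflavone F4.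
 - F4 is converted with t-BuOK (2 equiv, DMF, 0 °C) into its 7,4'-dianion, while the chelated 5-OH stays protonated.
 - One equivalent of prenyl bromide 10 should then alkylate the more basic, unhindered 4'-phenoxide rather than the carbonyl-stabilised 7-phenoxide, which is also flanked by the 8-methoxy group. This dianion selectivity is known for polyhydroxy(iso)flavones and leads to 22.

**Further compounds**
F1 | step 9 | N-methoxy-N-methyl-3-[4-(3-methylbut-2-enyloxy)phenyl]prop-2-ynamide | CON(C)C(=O)C#Cc1ccc(OCC=C(C)C)cc1
F2 | step 6 | 4-iodo-2-methoxy-5-(methoxymethoxy)-1,3-phenylene diacetate | COc1c(OC(C)=O)cc(OCOC)c(I)c1OC(C)=O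
F3 | step 6 | 7-hydroxy-8-methoxy-5-(methoxymethoxy)-4'-(3-methylbut-2-enyloxy)flavone | COc1c(O)cc(OCOC)c2c1oc(-c1ccc(OCC=C(C)C)cc1)cc2=O
F4 | step 12 | 5,7,4'-trihydroxy-3,8-dimethoxyflavone | COc1c(-c2ccc(O)cc2)oc2c(OC)c(O)cc(O)c2c1=O
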